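**Plan**

1. Retrosynthesis: after removal of four aryl TIPS ethers, the cyclohexenone ring of the bicyclo[3.3.1]nonane core is cut at its two bonds to the three-carbon enone unit (carbinol C–ketone C and ring-ether C–enone β-C). This leads back to a cyclopropane-fused indeno[2,1-b]furan-8-ol (a 2-alkoxy-1-arylcyclopropanol) carrying a (Z)-2-aryl-enynal arm.
2. Further cuts: cyclopropane CH2 (Simmons–Smith), aryl–C bond of the indanone (Nazarov), aroyl group (carbonylative Suzuki on a lactone enol phosphate), lactone (hydroboration/oxidation), the C–C bond between the O-bearing CH and the benzyl-bearing CH (anti allylboration), and the arm (anti-arylmagnesiation of propargyl alcohol, Sonogashira).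
3. Forward ring order: γ-lactone (future tetrahydrofuran) → 4,5-dihydrofuran → indanone on ring C → cyclopropane → in one flask, ring expansion to the tetralin ring and closure of the dihydropyran (8-oxabicyclo[3.2.1]octene) and the cyclohexenone.
4. Enabling feature: the CH2-bridged pair of oxygenated quaternary carbons shared by the tetralin and cyclohexenone rings, C(O-ring)–CH2–C(OH)(aryl), is a ring-opened 2-alkoxy-1-arylcyclopropanol. β-Scission of its alkoxy radical gives an α-oxy radical and an aryl ketone at exactly the two carbons that must bond to the β-carbon and the formyl carbon of an ynal.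
5. Stereochemistry: the O-bearing CH and benzyl-bearing CH come from a catalyst-controlled anti allylboration; the benzylic ring-fusion CH from torquoselective Nazarov closure anti to the benzyl group; both quaternary centres from the substrate (tether, then 1,3-diaxial bridge); the arm geometry from a chelated alkenylmagnesium.

Key step: step 21

Abbreviations: TIPS = triisopropylsilyl; TBS = tert-butyldimethylsilyl; TMS = trimethylsilyl; Bpin = 4,4,5,5-tetramethyl-1,3,2-dioxaborolan-2-yl; ArA = 2-methoxy-4-(TIPS-oxy)phenyl (ring A); ArB = 2,4-dimethoxy-3-(TIPS-oxy)phenyl (ring B); ring C = the catechol ring, carried as its bis-TIPS ether; (S)-TRIP = (S)-3,3′-bis(2,4,6-triisopropylphenyl)-1,1′-binaphthyl-2,2′-diyl hydrogen phosphate.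

Remark on the chemistry: (S)-TRIP is assumed to select the aldehyde face that gives the carbinol configuration drawn for 21; if the sense is the opposite, (R)-TRIP is used.

**Route**

Step 1
Reactants: 1 2,6-dimethoxyphenol
Product: 2 (2,6-dimethoxyphenoxy)triisopropylsilane
Conditions: TIPSCl, imidazole, DMF, rt
Reagents that add atoms: chlorotriisopropylsilane CC(C)[Si](Cl)(C(C)C)C(C)C
Why: Phenol silylation gives an ether that is stable to bases and organometallics and is removed by fluoride at the end.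

Step 2
Reactants: 2 (2,6-dimethoxyphenoxy)triisopropylsilane
Product: 3 (3-bromo-2,6-dimethoxyphenoxy)triisopropylsilane
Conditions: N-bromosuccinimide, MeCN, 0 °C to rt
Reagents that add atoms: N-bromosuccinimide O=C1CCC(=O)N1Br
Why: Electrophilic aromatic bromination should go to the position ortho to one methoxy and para to the other, the most activated site.

Step 3
Reactants: 3 (3-bromo-2,6-dimethoxyphenoxy)triisopropylsilane; 4 prop-2-yn-1-ol
Product: 7 (Z)-2-ArB-3-iodoprop-2-en-1-ol, via aryl Grignard reagent 5 (not isolated), via alkenylmagnesium chelate 6 (not isolated)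
Conditions: Mg, THF; then CuI (10 mol%), 4 (0.35 equiv), THF, −10 °C to rt; then I2, −20 °C
Reagents that add atoms: iodine II
Why: Copper-catalysed, alkoxide-directed anti-arylmagnesiation of the propargylic alcohol puts aryl on C2 and magnesium on C3 inside a five-membered chelate, and iodinolysis with retention should give the Z iodide in which CH2O and iodine are cis.

Step 4
Reactants: 7 (Z)-2-ArB-3-iodoprop-2-en-1-ol; 8 tert-butyldimethyl(prop-2-yn-1-yloxy)silane
Product: 9 (Z)-6-(TBS-oxy)-2-ArB-hex-2-en-4-yn-1-ol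
Conditions: Pd(PPh3)2Cl2 (2 mol%), CuI (4 mol%), Et3N, THF, rt
Reagents that add atoms: none
Why: Sonogashira coupling of the alkenyl iodide should proceed with retention of the double-bond geometry.

Step 5
Reactants: 9 (Z)-6-(TBS-oxy)-2-ArB-hex-2-en-4-yn-1-ol
Product: 10 (Z)-6-(TBS-oxy)-2-ArB-hex-2-en-4-ynal
Conditions: MnO2, CH2Cl2, rt
Reagents that add atoms: none
Why: MnO2 oxidises the allylic primary alcohol selectively to the non-enolisable enal under neutral conditions.

Step 6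
Reactants: 11 4-bromo-3-methoxyphenol
Product: 12 (4-bromo-3-methoxyphenoxy)triisopropylsilane
Conditions: TIPSCl, imidazole, DMF, rt
Reagents that add atoms: chlorotriisopropylsilane CC(C)[Si](Cl)(C(C)C)C(C)C
Why: Phenol silylation as in step 1.

Step 7
Reactants: 12 (4-bromo-3-methoxyphenoxy)triisopropylsilane; 13 2-vinyloxirane
Product: 15 (E)-4-ArA-but-2-en-1-ol, via aryl Grignard reagent 14 (not isolated)
Conditions: Mg, THF, 50 °C; then CuI (10 mol%), 13, THF, −40 to 0 °C
Reagents that add atoms: none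
Why: Copper-catalysed SN2′ opening of the vinyl oxirane by the aryl Grignard reagent should give the E allylic alcohol.

Step 8
Reactants: 15 (E)-4-ArA-but-2-en-1-ol
Product: 16 (E)-2-(4-ArA-but-2-en-1-yl)-4,4,5,5-tetramethyl-1,3,2-dioxaborolane
Conditions: B2pin2, Pd(MeCN)4(BF4)2 (5 mol%), DMSO–MeOH, 40 °C
Reagents that add atoms: bis(pinacolato)diboron CC1(C)OB(OC1(C)C)B1OC(C)(C)C(C)(C)O1
Why: Palladium-catalysed allylic borylation of the alcohol through a π-allyl complex should give the linear E allylboronate.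

Step 9
Reactants: 17 4-bromobenzene-1,2-diol
Product: 18 4-bromo-1,2-bis(TIPS-oxy)benzene
Conditions: TIPSCl (2.4 equiv), imidazole, DMF, 40 °C
Reagents that add atoms: chlorotriisopropylsilane CC(C)[Si](Cl)(C(C)C)C(C)C
Why: Double silylation protects the catechol for the whole route.

Step 10
Reactants: 18 4-bromo-1,2-bis(TIPS-oxy)benzene
Product: 20 [3,4-bis(TIPS-oxy)phenyl]boronic acid, via aryllithium 19 (not isolated)
Conditions: n-BuLi, THF, −78 °C; then B(Oi-Pr)3; then aq. NH4Cl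
Reagents that add atoms: triisopropyl borate CC(C)OB(OC(C)C)OC(C)C; water O
Why: Bromine–lithium exchange and borylation give the boronic acid, and no silyl migration is expected because lithium is not ortho to a silyloxy group.

Step 11
Reactants: 10 (Z)-6-(TBS-oxy)-2-ArB-hex-2-en-4-ynal; 16 (E)-allylboronate
Product: 21 (5Z)-3,4-anti-3-(ArA-methyl)-5-ArB-9-(TBS-oxy)nona-1,5-dien-7-yn-4-ol (enantiomer drawn in the SMILES)
Conditions: (S)-TRIP (5 mol%), toluene, −30 °C; aqueous work-up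
Reagents that add atoms: none
Why: Chiral phosphoric acid-catalysed allylboration through a closed chair transition state should give the anti relationship from the E boronate and the absolute configuration from the catalyst, which sets the O-bearing and benzyl-bearing carbons.

Step 12
Reactants: 21 anti homoallylic alcohol
Product: 22 (5Z)-3,4-anti-3-(ArA-methyl)-5-ArB-9-(TBS-oxy)non-5-en-7-yne-1,4-diol
Conditions: 9-BBN (2.5 equiv), THF, 0 °C to rt; then H2O2, NaOAc, H2O, 0 °C
Reagents that add atoms: hydrogen peroxide OO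
Why: Anti-Markovnikov hydroboration–oxidation should take the monosubstituted alkene much faster than the internal alkyne or the trisubstituted alkene.

Step 13
Reactants: 22 1,4-diol
Product: 23 4,5-trans-4-(ArA-methyl)-5-[(Z)-1-ArB-5-(TBS-oxy)pent-1-en-3-yn-1-yl]dihydrofuran-2(3H)-one
Conditions: TEMPO (10 mol%), PhI(OAc)2 (2.5 equiv), CH2Cl2, rt
Reagents that add atoms: none
Why: Oxidative lactonisation should oxidise the primary alcohol, close the lactol and oxidise it to the γ-lactone without touching the stereocentres.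

Step 14
Reactants: 23 γ-lactone
Product: 24 2,3-trans-3-(ArA-methyl)-2-[(Z)-1-ArB-5-(TBS-oxy)pent-1-en-3-yn-1-yl]-2,3-dihydrofuran-5-yl diphenyl phosphate
Conditions: KN(SiMe3)2, (PhO)2P(O)Cl, THF, −78 °C
Reagents that add atoms: diphenyl chlorophosphate O=P(Cl)(Oc1ccccc1)Oc1ccccc1
Why: O-Phosphorylation of the kinetic lactone enolate gives the ketene acetal phosphate (enol phosphate formation).

Step 15
Reactants: 24 ketene acetal phosphate; 20 [3,4-bis(TIPS-oxy)phenyl]boronic acid
Product: 25 [3,4-bis(TIPS-oxy)phenyl]{4,5-trans-4-(ArA-methyl)-5-[(Z)-1-ArB-5-(TBS-oxy)pent-1-en-3-yn-1-yl]-4,5-dihydrofuran-2-yl}methanone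
Conditions: CO (1 atm), PdCl2(dppf) (5 mol%), K2CO3, anisole, 80 °C
Reagents that add atoms: carbon monoxide [C-]#[O+]
Why: Carbonylative Suzuki–Miyaura coupling (oxidative addition of the C–OP bond to zerovalent palladium, CO insertion, transmetalation) installs the aroyl group on the enol ether carbon.

Step 16
Reactants: 25 2-aroyl-4,5-dihydrofuran
Product: 26 (2,3-trans,3,3a-trans,3a,8a-cis)-3-(ArA-methyl)-2-[(Z)-1-ArB-5-(TBS-oxy)pent-1-en-3-yn-1-yl]-5,6-bis(TIPS-oxy)-2,3,3a,8a-tetrahydro-8H-indeno[2,1-b]furan-8-one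
Conditions: Sc(OTf)3 (10 mol%), LiClO4, ClCH2CH2Cl, 50 °C
Reagents that add atoms: none
Why: Lewis acid-catalysed Nazarov cyclisation of the polarised α-alkoxy aryl vinyl ketone should close para to a silyloxy group and anti to the adjacent benzyl group, and protonation of the enol can only give the cis ring fusion.

Step 17
Reactants: 26 indanone (TBS ether)
Product: 27 the same indanone with a free propargylic alcohol [2-substituent (Z)-1-ArB-5-hydroxypent-1-en-3-yn-1-yl]
Conditions: pyridinium p-toluenesulfonate, MeOH, 40 °C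
Reagents that add atoms: none
Why: Acid-catalysed methanolysis should cleave the primary alkyl TBS ether and leave the acid-stable aryl TIPS ethers.

Step 18
Reactants: 27 hydroxy indanone
Product: 28 (2,3-trans,3,3a-trans)-3-(ArA-methyl)-2-[(Z)-1-ArB-5-(TMS-oxy)pent-1-en-3-yn-1-yl]-5,6-bis(TIPS-oxy)-8-(TMS-oxy)-3,3a-dihydro-2H-indeno[2,1-b]furan
Conditions: Me3SiOTf (2.5 equiv), Et3N, CH2Cl2, 0 °C
Reagents that add atoms: trimethylsilyl trifluoromethanesulfonate C[Si](C)(C)OS(=O)(=O)C(F)(F)F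
Why: Soft enolisation–silylation gives the only possible silyl enol ether (one α-hydrogen) and silylates the primary alcohol.

Step 19
Reactants: 28 silyl enol ether
Product: 30 cyclopropanol diol (8,8a-methano-bridged tetrahydroindeno[2,1-b]furan-8-ol; CH2 anti to the tetrahydrofuran ring; free propargylic alcohol), via bis-TMS cyclopropane 29 (not isolated)
Conditions: Et2Zn, CH2I2, CH2Cl2, 0 °C to rt; then K2CO3, MeOH, 0 °C
Reagents that add atoms: diiodomethane ICI
Why: Simmons–Smith cyclopropanation (Furukawa conditions) should take the very electron-rich enol ether from the convex face, anti to the fused tetrahydrofuran, and methanolysis then frees both hydroxyls; the new CH2 is the future one-carbon bridge.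

Step 20
Reactants: 30 cyclopropanol diol
Product: 31 cyclopropanol ynal [2-substituent (Z)-1-ArB-5-oxopent-1-en-3-yn-1-yl]
Conditions: MnO2, CH2Cl2, rt
Reagents that add atoms: none
Why: MnO2 oxidises the propargylic primary alcohol to the ynal and cannot oxidise the tertiary cyclopropanol.

Step 21
Reactants: 31 cyclopropanol ynal
Product: 33 tetrakis-TIPS ether of the target, via ring-expanded keto-enal 32 (not isolated)
Conditions: (n-Bu4N)2CeCl6 (5 mol%), 9,10-diphenylanthracene (5 mol%), NaHCO3, MeCN, 400 nm LEDs, rt; then 2-(pentafluorophenyl)-6,7-dihydro-5H-pyrrolo[2,1-c][1,2,4]triazol-2-ium tetrafluoroborate (20 mol%), i-Pr2NEt, 40 °C, dark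
Reagents that add atoms: none
Why: Proposed new method: the tetravalent cerium alkoxide of the only free hydroxyl should undergo LMCT homolysis, and the alkoxy radical should open the internal cyclopropane bond, turning the indanol into a 1-tetralone with a tertiary α-alkoxy radical at the ring-ether carbon; this nucleophilic radical should add 6-exo-dig to the ynal β-carbon, the allenyloxyl radical should be reduced and protonated to the (Z)-enal 32, and the carbene added afterwards should convert the formyl carbon into an acyl anion (Breslow intermediate) that adds to the aryl ketone. The closest known reaction types are cerium-photocatalysed ring-opening Giese reactions of cycloalkanols, ring-expanding radical cyclisations of bicyclic cyclopropanols, and the carbene-catalysed intramolecular crossed aldehyde–ketone benzoin reaction; new are their union in one flask, the ynal acceptor and the α-oxy radical. Three rings arise: the tetralin ring by one-carbon ring expansion, the dihydropyran by 6-exo-dig radical closure, and the cyclohexenone by 6-exo-trig acyl-anion closure. The quaternary ring-ether carbon is set by the tether, because the arm on the neighbouring tetrahydrofuran carbon can reach only the face of the planar radical on which it stands, and the carbinol carbon is set by the bridge, because the acyl carbon held on that face can add to the ketone only 1,3-diaxially. The step needs internal rather than external cyclopropane cleavage (secured by the ring oxygen, which stabilises the radical), ring closure faster than oxidation or hydrogen loss to a naphthol (secured by the intramolecular, polarity-matched ynal), the Z enal (expected from protonation of the allenolate on the side away from the quaternary carbon, with reversible carbene addition able to return the E isomer), and benzoin rather than homoenolate chemistry (secured by the β,β-disubstituted enal and the aprotic medium).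

Step 22
Reactants: 33 tetrakis-TIPS ether of the target
Product: 34 CNP0246028.1 (target)
Conditions: HF·pyridine, pyridine, THF, 0 °C to rt
Reagents that add atoms: none
Why: Fluoride-mediated desilylation under buffered, non-basic conditions should free the four phenols without α-ketol rearrangement or catechol oxidation.

**Compound list**

1 | 2,6-dimethoxyphenol | COc1cccc(OC)c1O | starting material
2 | (2,6-dimethoxyphenoxy)triisopropylsilane | COc1cccc(OC)c1O[Si](C(C)C)(C(C)C)C(C)C | intermediate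
3 | (3-bromo-2,6-dimethoxyphenoxy)triisopropylsilane | COc1ccc(Br)c(OC)c1O[Si](C(C)C)(C(C)C)C(C)C | intermediate
4 | prop-2-yn-1-ol | C#CCO | starting material
5 | [2,4-dimethoxy-3-(triisopropylsilyloxy)phenyl]magnesium bromide | COc1ccc([Mg]Br)c(OC)c1O[Si](C(C)C)(C(C)C)C(C)C | intermediate
6 | bromomagnesium (Z)-3-(bromomagnesio)-2-ArB-prop-2-en-1-olate (O and Mg cis, chelate) | Br[Mg]OC/C(=C\[Mg]Br)c1ccc(OC)c(O[Si](C(C)C)(C(C)C)C(C)C)c1OC | intermediate
7 | (Z)-2-ArB-3-iodoprop-2-en-1-ol | OC/C(=C\I)c1ccc(OC)c(O[Si](C(C)C)(C(C)C)C(C)C)c1OC | intermediate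
8 | tert-butyldimethyl(prop-2-yn-1-yloxy)silane | C#CCO[Si](C)(C)C(C)(C)C | starting material
9 | (Z)-6-(tert-butyldimethylsilyloxy)-2-ArB-hex-2-en-4-yn-1-ol | OC/C(=C\C#CCO[Si](C)(C)C(C)(C)C)c1ccc(OC)c(O[Si](C(C)C)(C(C)C)C(C)C)c1OC | intermediate
10 | (Z)-6-(tert-butyldimethylsilyloxy)-2-ArB-hex-2-en-4-ynal | O=C/C(=C\C#CCO[Si](C)(C)C(C)(C)C)c1ccc(OC)c(O[Si](C(C)C)(C(C)C)C(C)C)c1OC | intermediate
11 | 4-bromo-3-methoxyphenol | COc1cc(O)ccc1Br | starting material
12 | (4-bromo-3-methoxyphenoxy)triisopropylsilane | COc1cc(O[Si](C(C)C)(C(C)C)C(C)C)ccc1Br | intermediate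
13 | 2-vinyloxirane (racemic) | C=CC1CO1 | starting material
14 | [2-methoxy-4-(triisopropylsilyloxy)phenyl]magnesium bromide | COc1cc(O[Si](C(C)C)(C(C)C)C(C)C)ccc1[Mg]Br | intermediate
15 | (E)-4-ArA-but-2-en-1-ol | COc1cc(O[Si](C(C)C)(C(C)C)C(C)C)ccc1C/C=C/CO | intermediate
16 | (E)-2-(4-ArA-but-2-en-1-yl)-4,4,5,5-tetramethyl-1,3,2-dioxaborolane | COc1cc(O[Si](C(C)C)(C(C)C)C(C)C)ccc1C/C=C/CB1OC(C)(C)C(C)(C)O1 | intermediate
17 | 4-bromobenzene-1,2-diol | Oc1ccc(Br)cc1O | starting material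
18 | 4-bromo-1,2-bis(triisopropylsilyloxy)benzene | Brc1ccc(O[Si](C(C)C)(C(C)C)C(C)C)c(O[Si](C(C)C)(C(C)C)C(C)C)c1 | intermediate
19 | [3,4-bis(triisopropylsilyloxy)phenyl]lithium | [Li]c1ccc(O[Si](C(C)C)(C(C)C)C(C)C)c(O[Si](C(C)C)(C(C)C)C(C)C)c1 | intermediate
20 | [3,4-bis(triisopropylsilyloxy)phenyl]boronic acid | OB(O)c1ccc(O[Si](C(C)C)(C(C)C)C(C)C)c(O[Si](C(C)C)(C(C)C)C(C)C)c1 | intermediate
21 | (5Z)-3,4-anti-3-(ArA-methyl)-5-ArB-9-(TBS-oxy)nona-1,5-dien-7-yn-4-ol | COc1cc(O[Si](C(C)C)(C(C)C)C(C)C)ccc1C[C@@H](C=C)[C@H](O)/C(=C\C#CCO[Si](C)(C)C(C)(C)C)c1ccc(OC)c(O[Si](C(C)C)(C(C)C)C(C)C)c1OC | intermediate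
22 | (5Z)-3,4-anti-3-(ArA-methyl)-5-ArB-9-(TBS-oxy)non-5-en-7-yne-1,4-diol | COc1cc(O[Si](C(C)C)(C(C)C)C(C)C)ccc1C[C@@H](CCO)[C@H](O)/C(=C\C#CCO[Si](C)(C)C(C)(C)C)c1ccc(OC)c(O[Si](C(C)C)(C(C)C)C(C)C)c1OC | intermediate
23 | 4,5-trans-4-(ArA-methyl)-5-[(Z)-1-ArB-5-(TBS-oxy)pent-1-en-3-yn-1-yl]dihydrofuran-2(3H)-one | COc1cc(O[Si](C(C)C)(C(C)C)C(C)C)ccc1C[C@H]1CC(=O)O[C@@H]1/C(=C\C#CCO[Si](C)(C)C(C)(C)C)c1ccc(OC)c(O[Si](C(C)C)(C(C)C)C(C)C)c1OC | intermediate
24 | 2,3-trans-3-(ArA-methyl)-2-[(Z)-1-ArB-5-(TBS-oxy)pent-1-en-3-yn-1-yl]-2,3-dihydrofuran-5-yl diphenyl phosphate | COc1cc(O[Si](C(C)C)(C(C)C)C(C)C)ccc1C[C@H]1C=C(OP(=O)(Oc2ccccc2)Oc2ccccc2)O[C@@H]1/C(=C\C#CCO[Si](C)(C)C(C)(C)C)c1ccc(OC)c(O[Si](C(C)C)(C(C)C)C(C)C)c1OC | intermediate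
25 | [3,4-bis(TIPS-oxy)phenyl]{4,5-trans-4-(ArA-methyl)-5-[(Z)-1-ArB-5-(TBS-oxy)pent-1-en-3-yn-1-yl]-4,5-dihydrofuran-2-yl}methanone | COc1cc(O[Si](C(C)C)(C(C)C)C(C)C)ccc1C[C@H]1C=C(C(=O)c2ccc(O[Si](C(C)C)(C(C)C)C(C)C)c(O[Si](C(C)C)(C(C)C)C(C)C)c2)O[C@@H]1/C(=C\C#CCO[Si](C)(C)C(C)(C)C)c1ccc(OC)c(O[Si](C(C)C)(C(C)C)C(C)C)c1OC | intermediate
26 | (2,3-trans,3,3a-trans,3a,8a-cis)-3-(ArA-methyl)-2-[(Z)-1-ArB-5-(TBS-oxy)pent-1-en-3-yn-1-yl]-5,6-bis(TIPS-oxy)-2,3,3a,8a-tetrahydro-8H-indeno[2,1-b]furan-8-one | COc1cc(O[Si](C(C)C)(C(C)C)C(C)C)ccc1C[C@@H]1[C@@H](/C(=C\C#CCO[Si](C)(C)C(C)(C)C)c2ccc(OC)c(O[Si](C(C)C)(C(C)C)C(C)C)c2OC)O[C@H]2C(=O)c3cc(O[Si](C(C)C)(C(C)C)C(C)C)c(O[Si](C(C)C)(C(C)C)C(C)C)cc3[C@@H]12 | intermediate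
27 | as 26, with 2-[(Z)-1-ArB-5-hydroxypent-1-en-3-yn-1-yl] | COc1cc(O[Si](C(C)C)(C(C)C)C(C)C)ccc1C[C@@H]1[C@@H](/C(=C\C#CCO)c2ccc(OC)c(O[Si](C(C)C)(C(C)C)C(C)C)c2OC)O[C@H]2C(=O)c3cc(O[Si](C(C)C)(C(C)C)C(C)C)c(O[Si](C(C)C)(C(C)C)C(C)C)cc3[C@@H]12 | intermediate
28 | (2,3-trans,3,3a-trans)-3-(ArA-methyl)-2-[(Z)-1-ArB-5-(TMS-oxy)pent-1-en-3-yn-1-yl]-5,6-bis(TIPS-oxy)-8-(TMS-oxy)-3,3a-dihydro-2H-indeno[2,1-b]furan | COc1cc(O[Si](C(C)C)(C(C)C)C(C)C)ccc1C[C@@H]1[C@@H](/C(=C\C#CCO[Si](C)(C)C)c2ccc(OC)c(O[Si](C(C)C)(C(C)C)C(C)C)c2OC)OC2=C(O[Si](C)(C)C)c3cc(O[Si](C(C)C)(C(C)C)C(C)C)c(O[Si](C(C)C)(C(C)C)C(C)C)cc3[C@@H]12 | intermediate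
29 | bis-TMS cyclopropane: CH2 added across C8–C8a of 28 on the face anti to the tetrahydrofuran ring | COc1cc(O[Si](C(C)C)(C(C)C)C(C)C)ccc1C[C@@H]1[C@@H](/C(=C\C#CCO[Si](C)(C)C)c2ccc(OC)c(O[Si](C(C)C)(C(C)C)C(C)C)c2OC)O[C@@]23C[C@]2(O[Si](C)(C)C)c2cc(O[Si](C(C)C)(C(C)C)C(C)C)c(O[Si](C(C)C)(C(C)C)C(C)C)cc2[C@@H]13 | intermediate
30 | cyclopropanol diol: as 29 with both TMS ethers cleaved (tertiary cyclopropanol and primary propargylic alcohol) | COc1cc(O[Si](C(C)C)(C(C)C)C(C)C)ccc1C[C@@H]1[C@@H](/C(=C\C#CCO)c2ccc(OC)c(O[Si](C(C)C)(C(C)C)C(C)C)c2OC)O[C@@]23C[C@]2(O)c2cc(O[Si](C(C)C)(C(C)C)C(C)C)c(O[Si](C(C)C)(C(C)C)C(C)C)cc2[C@@H]13 | intermediate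
31 | cyclopropanol ynal: as 30 with the propargylic alcohol oxidised to the aldehyde | COc1cc(O[Si](C(C)C)(C(C)C)C(C)C)ccc1C[C@@H]1[C@@H](/C(=C\C#CC=O)c2ccc(OC)c(O[Si](C(C)C)(C(C)C)C(C)C)c2OC)O[C@@]23C[C@]2(O)c2cc(O[Si](C(C)C)(C(C)C)C(C)C)c(O[Si](C(C)C)(C(C)C)C(C)C)cc2[C@@H]13 | intermediate
32 | ring-expanded keto-enal: 1-tetralone fused to the 8-oxabicyclo[3.2.1]oct-3-ene, with a (Z)-formylmethylidene group on the carbon next to the quaternary ring-ether carbon (CHO cis to that carbon) | COc1cc(O[Si](C(C)C)(C(C)C)C(C)C)ccc1C[C@@H]1[C@@H]2O[C@@]3(CC(=O)c4cc(O[Si](C(C)C)(C(C)C)C(C)C)c(O[Si](C(C)C)(C(C)C)C(C)C)cc4[C@@H]13)/C(=C\C=O)C=C2c1ccc(OC)c(O[Si](C(C)C)(C(C)C)C(C)C)c1OC | intermediate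
33 | tetrakis-TIPS ether of the target (all four phenols silylated, tertiary alcohol free) | COc1cc(O[Si](C(C)C)(C(C)C)C(C)C)ccc1C[C@@H]1[C@@H]2O[C@@]34C[C@@](O)(C(=O)C=C3C=C2c2ccc(OC)c(O[Si](C(C)C)(C(C)C)C(C)C)c2OC)c2cc(O[Si](C(C)C)(C(C)C)C(C)C)c(O[Si](C(C)C)(C(C)C)C(C)C)cc2[C@@H]14 | intermediate
34 | CNP0246028.1 | COc1cc(O)ccc1C[C@@H]1[C@@H]2O[C@@]34C[C@@](O)(C(=O)C=C3C=C2c2ccc(OC)c(O)c2OC)c2cc(O)c(O)cc2[C@@H]14 | target

**Totals and risks**

Total step count: 22. Longest linear sequence: 17 steps (steps 1–5, then 11–22).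

Steps most likely to fail:

1. Step 21 (Proposed new method). What may go wrong: oxidation of the α-oxy radical or hydrogen loss with aromatisation to a naphthol before ring closure; protonation to the wrong enal geometry; diversion of the carbene into homoenolate or redox pathways; base-induced β-elimination of the ring oxygen from the β-alkoxy ketone. Fallback (known chemistry, separate operations), setting out from 31 and returning at 33: the cerium-photocatalysed ring-opening radical cyclisation is run alone and keto-enal 32 is isolated. SmI2 (THF, t-BuOH, −78 °C) then joins the aryl ketone and the aldehyde by intramolecular pinacol coupling to give the cis-diol, the tetrakis-TIPS 1,2-diol F1 (new carbinol centre undefined, lost in the next operation). MnO2 oxidises the allylic secondary alcohol of F1 to the enone, which is 33.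

2. Step 16. What may go wrong: acid-induced ionisation and oligomerisation of the electron-rich aryl-enyne arm, loss of silyl ethers, or poor torquoselectivity. Fallback, setting out from 24 and returning at 26: methoxycarbonylation of 24 (CO, MeOH, Pd(PPh3)4, Et3N) gives the methyl 4,5-dihydrofuran-2-carboxylate F2. Separately, commercial 4,5-dibromobenzene-1,2-diol is silylated to 1,2-dibromo-4,5-bis(TIPS-oxy)benzene F3, and a single bromine–lithium exchange (n-BuLi, −100 °C) with B(Oi-Pr)3 gives (2-bromo-4,5-bis(TIPS-oxy)phenyl)boronic acid F4. Conjugate addition of F4 to F2 ([Rh(OH)(cod)]2, dioxane–H2O) should give the methyl 3-aryl-tetrahydrofuran-2-carboxylate F5 (aryl anti to the benzyl group, ester cis to aryl by protonation anti to the new aryl group). Bromine–lithium exchange on F5 (t-BuLi, −100 °C) closes the indanone by intramolecular acylation (Parham cyclisation) to give 26.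

3. Step 15. What may go wrong: direct, non-carbonylative coupling, or hydrolysis and decomposition of the five-membered ketene acetal phosphate. Fallback, setting out from 23 and returning at 25: diisobutylaluminium hydride (−78 °C) reduces the lactone to the lactol F6. Mesylation–elimination (MsCl, Et3N) gives the 2,3-trans-2,3-disubstituted 2,3-dihydrofuran F7. Its vinylic hydrogen next to oxygen is removed with t-BuLi (THF, −78 to 0 °C) and the lithio species is acylated with N-methoxy-N-methyl-3,4-bis(TIPS-oxy)benzamide F8 (from aryllithium 19 and N-methoxy-N-methylcarbamoyl chloride) to give 25.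

**Further compounds**

F1 | step 21 | tetrakis-TIPS 1,2-diol (pinacol product: secondary allylic alcohol next to the tertiary carbinol) | COc1cc(O[Si](C(C)C)(C(C)C)C(C)C)ccc1C[C@@H]1[C@@H]2O[C@@]34C[C@@](O)(C(O)C=C3C=C2c2ccc(OC)c(O[Si](C(C)C)(C(C)C)C(C)C)c2OC)c2cc(O[Si](C(C)C)(C(C)C)C(C)C)c(O[Si](C(C)C)(C(C)C)C(C)C)cc2[C@@H]14
F2 | step 16 | methyl 4,5-trans-4-(ArA-methyl)-5-[(Z)-1-ArB-5-(TBS-oxy)pent-1-en-3-yn-1-yl]-4,5-dihydrofuran-2-carboxylate | COc1cc(O[Si](C(C)C)(C(C)C)C(C)C)ccc1C[C@H]1C=C(C(=O)OC)O[C@@H]1/C(=C\C#CCO[Si](C)(C)C(C)(C)C)c1ccc(OC)c(O[Si](C(C)C)(C(C)C)C(C)C)c1OC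
F3 | step 16 | 1,2-dibromo-4,5-bis(triisopropylsilyloxy)benzene | Brc1cc(O[Si](C(C)C)(C(C)C)C(C)C)c(O[Si](C(C)C)(C(C)C)C(C)C)cc1Br
F4 | step 16 | (2-bromo-4,5-bis(triisopropylsilyloxy)phenyl)boronic acid | OB(O)c1cc(O[Si](C(C)C)(C(C)C)C(C)C)c(O[Si](C(C)C)(C(C)C)C(C)C)cc1Br
F5 | step 16 | methyl (2,3-cis,3,4-trans,4,5-trans)-3-[2-bromo-4,5-bis(TIPS-oxy)phenyl]-4-(ArA-methyl)-5-[(Z)-1-ArB-5-(TBS-oxy)pent-1-en-3-yn-1-yl]tetrahydrofuran-2-carboxylate | COc1cc(O[Si](C(C)C)(C(C)C)C(C)C)ccc1C[C@@H]1[C@@H](/C(=C\C#CCO[Si](C)(C)C(C)(C)C)c2ccc(OC)c(O[Si](C(C)C)(C(C)C)C(C)C)c2OC)O[C@@H](C(=O)OC)[C@H]1c1cc(O[Si](C(C)C)(C(C)C)C(C)C)c(O[Si](C(C)C)(C(C)C)C(C)C)cc1Br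
F6 | step 15 | 4,5-trans-4-(ArA-methyl)-5-[(Z)-1-ArB-5-(TBS-oxy)pent-1-en-3-yn-1-yl]tetrahydrofuran-2-ol (anomer mixture) | COc1cc(O[Si](C(C)C)(C(C)C)C(C)C)ccc1C[C@H]1CC(O)O[C@@H]1/C(=C\C#CCO[Si](C)(C)C(C)(C)C)c1ccc(OC)c(O[Si](C(C)C)(C(C)C)C(C)C)c1OC
F7 | step 15 | 2,3-trans-3-(ArA-methyl)-2-[(Z)-1-ArB-5-(TBS-oxy)pent-1-en-3-yn-1-yl]-2,3-dihydrofuran | COc1cc(O[Si](C(C)C)(C(C)C)C(C)C)ccc1C[C@H]1C=CO[C@@H]1/C(=C\C#CCO[Si](C)(C)C(C)(C)C)c1ccc(OC)c(O[Si](C(C)C)(C(C)C)C(C)C)c1OC
F8 | step 15 | N-methoxy-N-methyl-3,4-bis(triisopropylsilyloxy)benzamide | CON(C)C(=O)c1ccc(O[Si](C(C)C)(C(C)C)C(C)C)c(O[Si](C(C)C)(C(C)C)C(C)C)c1
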